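**Plan**
- **Cuts:** first O1–C2 of ring C (oxa-Michael, back to a 2'-hydroxychalcone). Then C4a–C8a of ring A (Claisen closure, back to a 2-pyrone). Then C4–C4a (acylation of the pyrone 6-methyl group), and last the C8–prenyl bond.
- **Enabling feature:** ring A (C4a, C5, C6, C7, C8, C8a) carries oxygen on C5, C7 and C8a and the acyl carbon C4 on C4a, which is the pattern of a folded tetraketide. C8a, C8 (prenyl), C7 (OMe), C6 and C5 map one to one onto C2, C3, C4, C5 and C6 of a 4-methoxy-3-prenyl-2-pyrone.
- **Forward:** the pyrone is prenylated at C3, O-methylated, and acylated at its 6-methyl group with the 4-methoxycinnamoyl unit, so ring B arrives ready-made. Mg(OMe)2 then converts the pyrone into ring A, and ring C closes last.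
- **Stereochemistry:** C2 is the only stereocentre. It is set as S in the ring C closure by a cinchona-derived bifunctional thiourea. The 6'-hydroxyl is silylated beforehand, so only the prenyl-flanked 2'-hydroxyl can add (8-prenyl, not 6-prenyl).

Key step: step 5

Assumption: the member of the pseudoenantiomeric thiourea pair that furnishes 2S is the one used in step 7. The sense of induction on this substrate cannot be predicted with confidence and is to be checked by circular dichroism on 14.

**Step 1**
Reactants: 1 4-hydroxy-6-methylpyran-2-one (triacetic acid lactone); 2 3-methylbut-2-enyl acetate (prenyl acetate)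
Product: 3 4-hydroxy-6-methyl-3-(3-methylbut-2-enyl)pyran-2-one
Conditions: 1 (1.5 equiv), Pd(PPh3)4 (5 mol %), DBU (1 equiv), THF, 60 °C
Reagents that add atoms: none
Why: In this Tsuji–Trost allylation the acidic pyrone enolate attacks the unsubstituted terminus of the 1,1-dimethylallyl complex of divalent palladium, any O-prenyl ether is re-ionised by zerovalent palladium so the reaction should drain to the thermodynamic C3-prenyl product, and the excess of 1 holds back a second allylation.

**Step 2**
Reactants: 3 4-hydroxy-6-methyl-3-(3-methylbut-2-enyl)pyran-2-one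
Product: 4 4-methoxy-6-methyl-3-(3-methylbut-2-enyl)pyran-2-one
Conditions: Me2SO4 (1.1 equiv), K2CO3, acetone, reflux
Reagents that add atoms: dimethyl sulfate, COS(=O)(=O)OC
Why: This is O-alkylation of a vinylogous acid with a hard methylating agent, which on 4-hydroxy-2-pyrones favours the 4-methoxy-2-pyrone over the 2-methoxy-4-pyrone and over C-methylation at the already substituted C3.

**Step 3**
Reactants: 5 (E)-4-methoxycinnamic acid
Product: 7 (E)-N-methoxy-3-(4-methoxyphenyl)-N-methylprop-2-enamide, via acyl imidazolide 6 (not isolated)
Conditions: 1,1'-carbonyldiimidazole, CH2Cl2, rt; then MeNH(OMe)·HCl, rt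
Reagents that add atoms: N,O-dimethylhydroxylamine hydrochloride, CNOC.Cl
Why: Weinreb amide formation through the acyl imidazolide is a neutral amide coupling that leaves the E-alkene and the aryl ether untouched.

**Step 4**
Reactants: 4 4-methoxy-6-methyl-3-(3-methylbut-2-enyl)pyran-2-one; 7 (E)-N-methoxy-3-(4-methoxyphenyl)-N-methylprop-2-enamide
Product: 10 4-methoxy-6-[(E)-4-(4-methoxyphenyl)-2-oxobut-3-enyl]-3-(3-methylbut-2-enyl)pyran-2-one, via lithium dienolate 8 (not isolated), via chelated tetrahedral adduct 9 (not isolated)
Conditions: LiN(iPr)2 (1.05 equiv), THF, −78 °C; 7, −78 to −40 °C; AcOH, −78 °C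
Reagents that add atoms: none
Why: In this Weinreb ketone synthesis with a vinylogous ester enolate, C3 is blocked so the amide base deprotonates only the C6 methyl group, the lithium dienolate should add 1,2 because the 4-methoxyphenyl group deactivates the β-carbon of 7, and adduct 9 withholds the acidic β-keto pyrone until the acid quench.

**Step 5**
Reactants: 10 4-methoxy-6-[(E)-4-(4-methoxyphenyl)-2-oxobut-3-enyl]-3-(3-methylbut-2-enyl)pyran-2-one
Product: 12 (E)-1-[2,6-dihydroxy-4-methoxy-3-(3-methylbut-2-enyl)phenyl]-3-(4-methoxyphenyl)prop-2-en-1-one, via ring-opened methyl ester 11 (not isolated)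
Conditions: Mg(OMe)2 (4 equiv, commercial solution), MeOH, reflux; then 1 M HCl, 0 °C
Reagents that add atoms: none
Why: Methoxide adds to the lactone carbonyl (pyrone C2) and opens the ring to methyl ester 11, whose tetrasubstituted enol ether alkene, inherited from pyrone C3=C4, places the ester carbon and the diketone arm on the same side. The methylene flanked by the two ketones is deprotonated and held as a magnesium chelate; this carbon (future C4a) attacks the ester carbon (future C8a), methoxide leaves, and enolisation of the resulting cyclohexenedione aromatises ring A. The closest known reaction type is the base-induced Claisen (Dieckmann-like) cyclisation of 6-(2-oxoalkyl)-4-methoxy-2-pyrones and of 3,5,7-triketo esters to acylphloroglucinols. Ring A closes 6-exo-trig, by acyl substitution at a carbonyl group that lies outside the forming ring, and no stereocentre is created. The step needs Claisen rather than aldol folding and a fixed position for methoxy and prenyl: in 11 the carbon next to the ester bears no hydrogen and its neighbour is locked as a methyl enol ether, so the aldol donor is absent, and pyrone C4-OMe and C3-prenyl become C7-OMe and C8-prenyl by connectivity alone. Reversible additions to the enone should be drained by the irreversible aromatisation, chelation by magnesium should shield the 1,3-diketone from retro-Claisen cleavage, and the alkaline medium should hold 12 as its open bis-phenolate until the cold acid quench, after which it is used at once.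

**Step 6**
Reactants: 12 (E)-1-[2,6-dihydroxy-4-methoxy-3-(3-methylbut-2-enyl)phenyl]-3-(4-methoxyphenyl)prop-2-en-1-one
Product: 13 (E)-1-[6-(tert-butyldimethylsilyloxy)-2-hydroxy-4-methoxy-3-(3-methylbut-2-enyl)phenyl]-3-(4-methoxyphenyl)prop-2-en-1-one
Conditions: TBSOTf (1.05 equiv), 2,6-lutidine, CH2Cl2, −78 °C
Reagents that add atoms: tert-butyldimethylsilyl trifluoromethanesulfonate, CC(C)(C)[Si](C)(C)OS(=O)(=O)C(F)(F)F
Why: In this kinetic silylation of a phenol the 6'-hydroxyl has only hydrogen as its outer neighbour while the 2'-hydroxyl is pressed by the prenyl group into the stronger hydrogen bond to the ketone, so one equivalent of the bulky silyl triflate should take the 6'-oxygen, and at −78 °C with a weak hindered base this should outrun closure to a flavanone.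

**Step 7**
Reactants: 13 (E)-1-[6-(tert-butyldimethylsilyloxy)-2-hydroxy-4-methoxy-3-(3-methylbut-2-enyl)phenyl]-3-(4-methoxyphenyl)prop-2-en-1-one
Product: 14 (2S)-5-(tert-butyldimethylsilyloxy)-7-methoxy-2-(4-methoxyphenyl)-8-(3-methylbut-2-enyl)-2,3-dihydrochromen-4-one
Conditions: N-[3,5-bis(trifluoromethyl)phenyl]-N'-(6'-methoxycinchonan-9-yl)thiourea (10 mol %) of the series, 9-epi-quinidine or 9-epi-quinine, that gives the drawn configuration, toluene, 0 °C; filtration through silica
Reagents that add atoms: none
Why: In this organocatalytic asymmetric intramolecular oxa-Michael addition of a 2'-hydroxychalcone (6-endo-trig) the quinuclidine nitrogen deprotonates the only free phenol while the thiourea binds the enone carbonyl, so the phenolate is delivered to the Si face of C-β and sets C2 as S, only the 8-prenyl isomer can form, and prompt removal of the catalyst keeps the reversible addition from eroding the enantiomeric purity.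

**Step 8**
Reactants: 14 (2S)-5-(tert-butyldimethylsilyloxy)-7-methoxy-2-(4-methoxyphenyl)-8-(3-methylbut-2-enyl)-2,3-dihydrochromen-4-one
Product: 15 flowerine, (2S)-5-hydroxy-7-methoxy-2-(4-methoxyphenyl)-8-(3-methylbut-2-enyl)-2,3-dihydrochromen-4-one
Conditions: Bu4NF, AcOH (1 equiv each), THF, 0 °C
Reagents that add atoms: none
Why: Fluoride cleavage of the aryl silyl ether under acetic acid buffering keeps the medium free of phenolate and enolate, so ring C should not open by retro-oxa-Michael reaction, C2 stays S, the 8-prenyl isomer cannot drift to the 6-prenyl isomer, and the prenyl alkene is inert.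

**Compound list**
1 | 4-hydroxy-6-methylpyran-2-one (triacetic acid lactone) | CC1=CC(O)=CC(=O)O1 | starting material
2 | 3-methylbut-2-enyl acetate (prenyl acetate) | CC(=O)OCC=C(C)C | starting material
3 | 4-hydroxy-6-methyl-3-(3-methylbut-2-enyl)pyran-2-one | CC1=CC(O)=C(CC=C(C)C)C(=O)O1 | intermediate
4 | 4-methoxy-6-methyl-3-(3-methylbut-2-enyl)pyran-2-one | CC1=CC(OC)=C(CC=C(C)C)C(=O)O1 | intermediate
5 | (E)-4-methoxycinnamic acid | COc1ccc(/C=C/C(=O)O)cc1 | starting material
6 | (E)-1-(imidazol-1-yl)-3-(4-methoxyphenyl)prop-2-en-1-one (acyl imidazolide, not isolated) | COc1ccc(/C=C/C(=O)n2ccnc2)cc1 | intermediate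
7 | (E)-N-methoxy-3-(4-methoxyphenyl)-N-methylprop-2-enamide | COc1ccc(/C=C/C(=O)N(C)OC)cc1 | intermediate
8 | [4-methoxy-3-(3-methylbut-2-enyl)-2-oxopyran-6-yl]methyllithium (delocalised lithium dienolate, not isolated) | [Li]CC1=CC(OC)=C(CC=C(C)C)C(=O)O1 | intermediate
9 | lithium (E)-2-[methoxy(methyl)amino]-4-(4-methoxyphenyl)-1-[4-methoxy-3-(3-methylbut-2-enyl)-2-oxopyran-6-yl]but-3-en-2-olate (racemic chelated adduct, not isolated) | COc1ccc(/C=C/C(O[Li])(CC2=CC(OC)=C(CC=C(C)C)C(=O)O2)N(C)OC)cc1 | intermediate
10 | 4-methoxy-6-[(E)-4-(4-methoxyphenyl)-2-oxobut-3-enyl]-3-(3-methylbut-2-enyl)pyran-2-one | COC1=C(CC=C(C)C)C(=O)OC(CC(=O)/C=C/c2ccc(OC)cc2)=C1 | intermediate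
11 | methyl (2E,8E)-3-methoxy-9-(4-methoxyphenyl)-2-(3-methylbut-2-enyl)-5,7-dioxonona-2,8-dienoate (present as its magnesium enolate, not isolated) | COC(=O)/C(CC=C(C)C)=C(/OC)CC(=O)CC(=O)/C=C/c1ccc(OC)cc1 | intermediate
12 | (E)-1-[2,6-dihydroxy-4-methoxy-3-(3-methylbut-2-enyl)phenyl]-3-(4-methoxyphenyl)prop-2-en-1-one | COc1ccc(/C=C/C(=O)c2c(O)cc(OC)c(CC=C(C)C)c2O)cc1 | intermediate
13 | (E)-1-[6-(tert-butyldimethylsilyloxy)-2-hydroxy-4-methoxy-3-(3-methylbut-2-enyl)phenyl]-3-(4-methoxyphenyl)prop-2-en-1-one | COc1ccc(/C=C/C(=O)c2c(O[Si](C)(C)C(C)(C)C)cc(OC)c(CC=C(C)C)c2O)cc1 | intermediate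
14 | (2S)-5-(tert-butyldimethylsilyloxy)-7-methoxy-2-(4-methoxyphenyl)-8-(3-methylbut-2-enyl)-2,3-dihydrochromen-4-one | COc1ccc([C@@H]2CC(=O)c3c(O[Si](C)(C)C(C)(C)C)cc(OC)c(CC=C(C)C)c3O2)cc1 | intermediate
15 | flowerine, (2S)-5-hydroxy-7-methoxy-2-(4-methoxyphenyl)-8-(3-methylbut-2-enyl)-2,3-dihydrochromen-4-one | COc1ccc([C@@H]2CC(=O)c3c(O)cc(OC)c(CC=C(C)C)c3O2)cc1 | target

Total step count: 8. Longest linear sequence: 7 (steps 1, 2, 4, 5, 6, 7, 8).

**Steps most likely to fail**

**Risk 1, step 7.**
- What may go wrong: facial selectivity may be poor on an enone that carries no extra activating group. Reversible ring opening, eased by the electron-rich 4-methoxyphenyl group, may also erode the enantiomeric purity.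
- The fallback sets out from 13 and gives up catalyst control in the ring closure. Catalytic DBU in toluene should close ring C to the racemic silyl-protected flavanone F1.
- F1 is then resolved kinetically by Noyori-type asymmetric transfer hydrogenation with RuCl[(R,R)-TsDPEN](p-cymene) and the HCO2H/Et3N azeotrope.
- This catalyst should deliver hydride to give a 4R alcohol. That is matched only with the 2R ketone, where hydride arrives anti to the aryl group.
- The 2R enantiomer should therefore be converted into the cis-(2R,4R)-flavan-4-ol F2, while the 2S ketone is left behind. After chromatography that ketone is 14, where the route is rejoined.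

**Risk 2, step 5.**
- What may go wrong: the enone may be consumed by methanol addition or by intramolecular Michael modes of the opened chain. Methoxide may remove the cinnamoyl group by retro-Claisen cleavage. The product may close early and unselectively to flavanones during acidification.
- The fallback keeps the pyrone-to-arene closure and the same C4a–C8a bond, but runs it before the enone exists.
- It sets out from 4. Dienolate 8 is acylated with N-methoxy-N-methylacetamide to give the acetonylpyrone F3.
- Mg(OMe)2 in refluxing MeOH should fold F3 into the prenylated acetophenone F4, which cannot cyclise and can be purified at leisure.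
- A Claisen–Schmidt condensation of F4 with 4-methoxybenzaldehyde in KOH/EtOH keeps the product as its open dianion. Cold acidification then comes back to the route at 12.

**Risk 3, step 4.**
- What may go wrong: the delocalised dienolate may attack the moderately electrophilic amide only sluggishly. Conjugate addition and decay of the anion on warming may compete.
- The fallback raises the electrophilicity and corrects the oxidation level afterwards.
- It sets out from 4. Dienolate 8 is added at −78 °C to (E)-4-methoxycinnamaldehyde in an aldol-type 1,2-addition, giving the racemic allylic alcohol F5.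
- F5 is oxidised with MnO2 in CH2Cl2, which is selective for allylic alcohols. The route is rejoined at 10.

**Further compounds**
F1 | step 7 | rac-5-(tert-butyldimethylsilyloxy)-7-methoxy-2-(4-methoxyphenyl)-8-(3-methylbut-2-enyl)-2,3-dihydrochromen-4-one | COc1ccc(C2CC(=O)c3c(O[Si](C)(C)C(C)(C)C)cc(OC)c(CC=C(C)C)c3O2)cc1
F2 | step 7 | (2R,4R)-5-(tert-butyldimethylsilyloxy)-7-methoxy-2-(4-methoxyphenyl)-8-(3-methylbut-2-enyl)-3,4-dihydro-2H-chromen-4-ol | COc1ccc([C@H]2C[C@@H](O)c3c(O[Si](C)(C)C(C)(C)C)cc(OC)c(CC=C(C)C)c3O2)cc1
F3 | step 5 | 4-methoxy-3-(3-methylbut-2-enyl)-6-(2-oxopropyl)pyran-2-one | COC1=C(CC=C(C)C)C(=O)OC(CC(C)=O)=C1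
F4 | step 5 | 1-[2,6-dihydroxy-4-methoxy-3-(3-methylbut-2-enyl)phenyl]ethanone | CC(=O)c1c(O)cc(OC)c(CC=C(C)C)c1O
F5 | step 4 | rac-6-[(E)-2-hydroxy-4-(4-methoxyphenyl)but-3-enyl]-4-methoxy-3-(3-methylbut-2-enyl)pyran-2-one | COC1=C(CC=C(C)C)C(=O)OC(CC(O)/C=C/c2ccc(OC)cc2)=C1
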